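I start from a ratio.

common to all: precatalyst 2.1 mM
- west: left-handed substrate 0.12 M; right-handed substrate 0.12 M; solid reagent 0.255 M; run made earlier
- south-west: left-handed substrate 0.19 M; right-handed substrate 0.19 M; solid reagent 0.255 M; run made earlier
- east: left-handed substrate 0.085 M; right-handed substrate 0.085 M; solid reagent 0.38 M; run made earlier
- flask: left-handed substrate 0.085 M; right-handed substrate 0.085 M; solid reagent 0.255 M; time 12 min

| run | time / min | right-handed substrate / % | left-handed substrate / % | left-handed product / % |
|---|---|---|---|---|
| west | 0.833 | 49.7 | 50.4 | 0 |
| west | 1.33 | 51.0 | 49.9 | 0.6 |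
| west | 2.00 | 48.4 | 50.1 | 0.5 |
| west | 2.50 | 48.6 | 47.5 | 3.3 |
| west | 4.00 | 44.3 | 42.9 | 7.5 |
| west | 6.00 | 42.7 | 33.8 | 16.3 |
| west | 10.0 | 33.9 | 22.5 | 27.7 |
| south-west | 0.833 | 51.1 | 49.7 | 0 |
| south-west | 1.33 | 48.5 | 49.5 | 0.7 |
| south-west | 2.00 | 48.2 | 48.4 | 1.6 |
| south-west | 2.50 | 49.6 | 47.8 | 2.4 |
| south-west | 4.00 | 46.6 | 45.2 | 6.6 |
| south-west | 6.00 | 43.8 | 40.0 | 11.3 |
| south-west | 10.0 | 38.9 | 27.5 | 23.1 |
| east | 0.833 | 49.8 | 49.3 | 0 |
| east | 2.50 | 49.8 | 49.3 | 0.7 |
| east | 4.00 | 47.0 | 43.2 | 6.5 |
| east | 6.00 | 39.6 | 32.1 | 17.1 |
| east | 10.0 | 28.4 | 16.3 | 34.7 |

(readings scatter by 1 percentage point)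

- catalyst is single-handed; left-handed substrate and right-handed substrate are mirror images of each other, charged as a racemate, each of them at the stated concentration
- as a solid, counted per litre of solution: solid reagent
- what was read earlier has a scatter of 1 percentage point, one standard deviation
- candidate steps: partner + catalyst + right-handed substrate -> catalyst + right-handed product; partner + precatalyst -> catalyst + spent reagent; solid reagent <-> partner; partner + catalyst + left-handed substrate -> catalyst + left-handed product
- at the start none of the solid reagent is in solution

- whether the excess of right-handed substrate over left-handed substrate among what is left of the two reaches 99 % by 12 min (yes / no)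
- the highest excess of right-handed substrate over left-handed substrate among what is left of the two up to 12 min

By the candidate steps, each substrate is lost at its own constant times c(partner) times c(catalyst) times its own c(substrate). Dividing the two rates cancels c(partner) and c(catalyst), however they move with time, so the integral closes: the logarithm of the fraction of left-handed substrate left, over the logarithm of the fraction of right-handed substrate left, is a fixed number. I call this number the selectivity factor, s = 1.98, as read from the east run at 10.0 min. The west run reads 2.05 at 10.0 min.

The ladder of times starts with this split, which holds from the first turnover. Next comes a lag: in the east run, left-handed product is still 0.7 % at 2.50 min. Then the last two east readings show right-handed substrate shrinking with a time constant of 12.0 min. The top rung is 99 %, which needs right-handed substrate down to 0.455 % of its charge. At that pace I estimate 64.9 min for this, longer than the 12 min allowed.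

Carrying the east run on to 12 min, although the flask has 0.255 M of solid reagent against 0.38 M, I reckon 48.1 % of the charged right-handed substrate left. With s this makes an excess of 34.5 %, and the excess grows as substrate falls. The forecast, holding that “the left-handed form reacts about twice as fast”, says no and 33 %, a little below my figure.

The flask gives no and 36.6 %.

    partner + catalyst + right-handed substrate → catalyst + right-handed product (k = 69.1 L² mol⁻² s⁻¹)
    partner + precatalyst → catalyst + spent reagent (k = 0.0571 L mol⁻¹ s⁻¹)
    solid reagent ⇌ partner, rate k3*(cs3 - [partner]) while solid is left; crystals form when [partner] > cs3 (solubility = 0.0540 M, k = 0.00585 s⁻¹)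
    partner + catalyst + left-handed substrate → catalyst + left-handed product (k = 139 L² mol⁻² s⁻¹)

At 12.0 min the flask keeps 22 % of its left-handed and 47 % of its right-handed substrate, and the left-handed step uses partner at 0.93 of the rate of the right-handed step. The s read before, times the ratio of what is left, gives 0.927. A neighbouring flask charged with 0.0036 M of precatalyst keeps, at the same time, 37 % of its right-handed substrate, for which s reckons an excess of 45.2 %, and its excess reaches 46.0 %.

Readings and results were computed with made-up constants; scatter was added.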